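Labdane numbering is used. Ring B is closed last across C8–C9: the exocyclic methylidene carbon C8 is the radical site left by a 2-bromoalkene, and C9 is the near carbon of an (E)-C9=C11 alkene that already carries the complete C11–C16 chain. The precursor is a ring A silyl enol ether (C4–O, C4=C5) whose C10 quaternary centre comes from a copper-catalysed asymmetric conjugate alkenylation. One 6-exo vinyl-radical closure then gives ring B, the C8=C17 methylidene, saturated C11 and the C9 centre, and unmasking the C4 ketone lets C5 settle to the trans ring fusion. The ketone is finally converted into the C4 methyl/acyloxymethyl centre.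

Key step: step 7

Remark: methyl hydrogen (R)-3-methylglutarate and (R)-2-methylbutanoic acid are taken as commercial single enantiomers; the epimer mixtures at C5 in 11 and 12 and at C4 in 19 are inconsequential because these centres are planarised in the following step.

Step 1
Reactants: 1 methyl hydrogen (R)-3-methylglutarate
Product: 3 (4S)-4-methyltetrahydro-2H-pyran-2-one, via hydroxy acid 2 (not isolated)
Conditions: LiBH4, THF, 0 °C → rt; then 2 M HCl, rt
Reagents that add atoms: none
Why: Chemoselective hydride reduction: LiBH4 should reduce the methyl ester but not the lithium carboxylate, and acidification closes the six-membered lactone without touching the stereocentre.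

Step 2
Reactants: 3 (4S)-4-methyltetrahydro-2H-pyran-2-one
Product: 5 (3R)-3-methylhex-5-yn-1-ol, via lactol 4 (not isolated)
Conditions: i-Bu2AlH, CH2Cl2, −78 °C; then MeOH, K2CO3, dimethyl (1-diazo-2-oxopropyl)phosphonate, −78 °C → rt
Reagents that add atoms: dimethyl (1-diazo-2-oxopropyl)phosphonate (CC(=O)C(=[N+]=[N-])P(=O)(OC)OC)
Why: Partial reduction should stop at the lactol, whose open hydroxy aldehyde undergoes Seyferth–Gilbert homologation with the Ohira–Bestmann reagent to the terminal alkyne (future C9≡C11); no stereocentre is formed.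

Step 3
Reactants: 5 (3R)-3-methylhex-5-yn-1-ol
Product: 6 tert-butyl(dimethyl){[(3R)-3-methylhex-5-yn-1-yl]oxy}silane
Conditions: TBSCl, imidazole, CH2Cl2, rt
Reagents that add atoms: tert-butyldimethylsilyl chloride (CC(C)(C)[Si](C)(C)Cl)
Why: Standard silylation of the primary alcohol masks the future C15 carboxyl carbon at the alcohol level so that the chain tolerates the aluminium hydride used next.

Step 4
Reactants: 6 tert-butyl(dimethyl){[(3R)-3-methylhex-5-yn-1-yl]oxy}silane; 7 3-methylcyclohex-2-en-1-one
Product: 10 ring A trimethylsilyl enol ether with the C10 quaternary centre, via alkenylalane 8 (not isolated), via aluminium enolate 9 (not isolated)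
Conditions: 6, i-Bu2AlH, heptane, 50 °C; then 7, copper thiophene-2-carboxylate (CuTC, 10 mol %), chiral phosphinamine ligand (SimplePhos type, 11 mol %), Et2O, −10 °C; then Me3SiOTf, THF, −10 °C → rt
Reagents that add atoms: trimethylsilyl trifluoromethanesulfonate (C[Si](C)(C)OS(=O)(=O)C(F)(F)F)
Why: Syn-hydroalumination should give the (E)-alkenylalane, whose copper-catalysed asymmetric conjugate addition to the β-methyl enone sets the C10 quaternary centre under ligand control (ligand enantiomer chosen for the S centre of 10), and the regiodefined aluminium enolate is trapped on oxygen.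

Step 5
Reactants: 10 ring A trimethylsilyl enol ether
Product: 13 (3S)-3-alkenyl-3-methyl-2-methylidenecyclohexan-1-one, via Mannich base 11 (not isolated), via ammonium iodide 12 (not isolated)
Conditions: H2C=NMe2+ Cl−, CH2Cl2, rt; then MeI, Et2O, rt; then DBU, CH2Cl2, rt
Reagents that add atoms: N,N-dimethylmethyleneiminium chloride (C=[N+](C)C.[Cl-])
Why: Regiospecific Mannich reaction of the silyl enol ether at C5, quaternisation and base-induced elimination (α-methylenation with an iminium salt) install C6 as the terminus of an exocyclic enone; no stereocentre is formed.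

Step 6
Reactants: 13 (3S)-3-alkenyl-3-methyl-2-methylidenecyclohexan-1-one
Product: 14 ring A trimethylsilyl enol ether carrying the 3-bromobut-3-enyl chain at C5
Conditions: (2-bromoallyl)trimethylsilane, InCl3 (10 mol %), Me3SiCl, CH2Cl2, −30 °C → rt; Et3N, pentane, non-aqueous work-up
Reagents that add atoms: (2-bromoallyl)trimethylsilane (C=C(Br)C[Si](C)(C)C)
Why: Hosomi–Sakurai conjugate allylation at the unhindered C6 with silyl transfer to the enolate oxygen should build C7–C8(Br)=C17 and leave C5 sp2 as the enol ether, so no stereocentre arises and the carbonyl stays masked.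

Step 7
Reactants: 14 ring A trimethylsilyl enol ether carrying the 3-bromobut-3-enyl chain at C5
Product: 17 trans-fused decalone (4aS,5R,8aS), via cyclized enol ether 15 (not isolated), via cis-fused ketone 16 (not isolated)
Conditions: (Me3Si)3SiH (1.3 equiv), AIBN (0.2 equiv), PhH, 80 °C, syringe-pump addition, 5 mM; then K2CO3, MeOH, rt
Reagents that add atoms: none
Why: The silyl radical abstracts bromine from 14 to give the σ-vinyl radical at C8, which adds to C9 of the (E)-C9=C11 alkene, and the resulting C11 radical is reduced by the silane, so that the C8–C9 bond, the C8=C17 methylidene and the saturated C11 arise together; the closest known reaction type is the tin- or silane-mediated 6-exo vinyl radical cyclization of 2-bromo-1,7-dienes. Ring B closes in the 6-exo-trig mode through a chair-like transition state fused to the ring A cyclohexene, in which C5 is still sp2 (enol ether carbon), so no ring-fusion isomer can form during C–C bond formation and the C4 carbonyl is masked against attack by the vinyl radical. The new C9 centre is set by the C10 quaternary centre: the C10 methyl is axial on the forming ring and allylic 1,3-strain keeps H9 eclipsed with the C10–C5 bond, so C11 should end equatorial and cis to the C10 methyl. Methanolysis then frees the C4 ketone, and carbonate equilibrates C5 (alpha to C4=O) through the cis-fused ketone 16 to the more stable trans ring fusion with H5 anti to the C10 methyl. The step needs 6-exo over 7-endo closure and cyclization faster than reduction or hydrogen transfer of the vinyl radical; the short tether held in place by the ring A double bond, slow silane addition and high dilution should secure both.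

Step 8
Reactants: 17 trans-fused decalone (4aS,5R,8aS)
Product: 19 C4 carbaldehyde (C4 epimers), via enol ether 18 (not isolated)
Conditions: Ph3P+CH2OMe Cl−, KOtBu, THF, 0 °C → rt; then aq. oxalic acid, THF, rt
Reagents that add atoms: (methoxymethyl)triphenylphosphonium chloride (COC[P+](c1ccccc1)(c1ccccc1)c1ccccc1.[Cl-]); water (O)
Why: Wittig methoxymethylenation of the C4 ketone and mild hydrolysis of the enol ether add C19 as a formyl group, while C5 is no longer epimerisable once C4 is sp2 or sp3 carbon-substituted.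

Step 9
Reactants: 19 C4 carbaldehyde (C4 epimers)
Product: 20 (1R,4aS,5R,8aS)-1,4a-dimethyl decalin-1-carbaldehyde
Conditions: KOtBu, MeI, THF, −40 → 0 °C
Reagents that add atoms: iodomethane (CI)
Why: C-alkylation of the exocyclic potassium enolate: methyl iodide should approach equatorially, away from the axial C10 methyl, so the formyl carbon C19 ends axial and cis to C20 (substrate control).

Step 10
Reactants: 20 (1R,4aS,5R,8aS)-1,4a-dimethyl decalin-1-carbaldehyde
Product: 21 C19 primary alcohol
Conditions: NaBH4, MeOH, 0 °C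
Reagents that add atoms: none
Why: Borohydride reduction of the neopentyl aldehyde gives the C19 carbinol without affecting the alkene or the silyl ether.

Step 11
Reactants: 21 C19 primary alcohol; 22 (2R)-2-methylbutanoic acid
Product: 23 C19 (2R)-2-methylbutanoate
Conditions: EDC·HCl, DMAP, CH2Cl2, rt
Reagents that add atoms: none
Why: Steglich esterification acylates the hindered neopentyl alcohol under conditions that should not epimerise the α-stereocentre of the acid.

Step 12
Reactants: 23 C19 (2R)-2-methylbutanoate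
Product: 24 target acid
Conditions: CrO3, aq. H2SO4, acetone, 0 °C
Reagents that add atoms: water (O)
Why: The aqueous acid of the Jones oxidation cleaves the primary silyl ether and the liberated alcohol is oxidised through the aldehyde hydrate to the C15 acid, while the hindered ester and the 1,1-disubstituted alkene should survive brief treatment at 0 °C.

Compound list

1 | methyl hydrogen (R)-3-methylglutarate, (3R)-5-methoxy-3-methyl-5-oxopentanoic acid | OC(=O)C[C@@H](C)CC(=O)OC | starting material
2 | (3S)-5-hydroxy-3-methylpentanoic acid (lithium salt in the flask) | OC(=O)C[C@@H](C)CCO | intermediate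
3 | (4S)-4-methyltetrahydro-2H-pyran-2-one | O=C1C[C@@H](C)CCO1 | intermediate
4 | (4S)-4-methyltetrahydro-2H-pyran-2-ol (anomers) | OC1C[C@@H](C)CCO1 | intermediate
5 | (3R)-3-methylhex-5-yn-1-ol | C#CC[C@@H](C)CCO | intermediate
6 | tert-butyl(dimethyl){[(3R)-3-methylhex-5-yn-1-yl]oxy}silane | C#CC[C@@H](C)CCO[Si](C)(C)C(C)(C)C | intermediate
7 | 3-methylcyclohex-2-en-1-one | CC1=CC(=O)CCC1 | starting material
8 | diisobutyl[(1E,4R)-6-{[tert-butyl(dimethyl)silyl]oxy}-4-methylhex-1-en-1-yl]alane | CC(C)C[Al](CC(C)C)/C=C/C[C@@H](C)CCO[Si](C)(C)C(C)(C)C | intermediate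
9 | {[(3S)-3-[(1E,4R)-6-{[tert-butyl(dimethyl)silyl]oxy}-4-methylhex-1-en-1-yl]-3-methylcyclohex-1-en-1-yl]oxy}(diisobutyl)alane | CC(C)C[Al](CC(C)C)OC1=C[C@](C)(/C=C/C[C@@H](C)CCO[Si](C)(C)C(C)(C)C)CCC1 | intermediate
10 | tert-butyl(dimethyl){[(3R,5E)-3-methyl-6-{(1S)-1-methyl-3-[(trimethylsilyl)oxy]cyclohex-2-en-1-yl}hex-5-en-1-yl]oxy}silane | C[Si](C)(C)OC1=C[C@](C)(/C=C/C[C@@H](C)CCO[Si](C)(C)C(C)(C)C)CCC1 | intermediate
11 | (3S)-3-[(1E,4R)-6-{[tert-butyl(dimethyl)silyl]oxy}-4-methylhex-1-en-1-yl]-2-[(dimethylamino)methyl]-3-methylcyclohexan-1-one (C-2 epimers) | CN(C)CC1C(=O)CCC[C@@]1(C)/C=C/C[C@@H](C)CCO[Si](C)(C)C(C)(C)C | intermediate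
12 | {[(2S)-2-[(1E,4R)-6-{[tert-butyl(dimethyl)silyl]oxy}-4-methylhex-1-en-1-yl]-2-methyl-6-oxocyclohexyl]methyl}trimethylammonium iodide (C-1 epimers) | C[N+](C)(C)CC1C(=O)CCC[C@@]1(C)/C=C/C[C@@H](C)CCO[Si](C)(C)C(C)(C)C.[I-] | intermediate
13 | (3S)-3-[(1E,4R)-6-{[tert-butyl(dimethyl)silyl]oxy}-4-methylhex-1-en-1-yl]-3-methyl-2-methylidenecyclohexan-1-one | C=C1C(=O)CCC[C@@]1(C)/C=C/C[C@@H](C)CCO[Si](C)(C)C(C)(C)C | intermediate
14 | {[(3R,5E)-6-{(1S)-2-(3-bromobut-3-en-1-yl)-1-methyl-3-[(trimethylsilyl)oxy]cyclohex-2-en-1-yl}-3-methylhex-5-en-1-yl]oxy}(tert-butyl)dimethylsilane | C=C(Br)CCC1=C(O[Si](C)(C)C)CCC[C@@]1(C)/C=C/C[C@@H](C)CCO[Si](C)(C)C(C)(C)C | intermediate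
15 | tert-butyl(dimethyl){[(3R)-3-methyl-5-{(1R,8aS)-8a-methyl-2-methylidene-5-[(trimethylsilyl)oxy]-1,2,3,4,6,7,8,8a-octahydronaphthalen-1-yl}pentyl]oxy}silane | C=C1CCC2=C(O[Si](C)(C)C)CCC[C@@]2(C)[C@@H]1CC[C@@H](C)CCO[Si](C)(C)C(C)(C)C | intermediate
16 | (4aS,5R,8aR)-5-[(3R)-5-{[tert-butyl(dimethyl)silyl]oxy}-3-methylpentyl]-4a-methyl-6-methylideneoctahydronaphthalen-1(2H)-one (cis-fused) | C=C1CC[C@H]2C(=O)CCC[C@@]2(C)[C@@H]1CC[C@@H](C)CCO[Si](C)(C)C(C)(C)C | intermediate
17 | (4aS,5R,8aS)-5-[(3R)-5-{[tert-butyl(dimethyl)silyl]oxy}-3-methylpentyl]-4a-methyl-6-methylideneoctahydronaphthalen-1(2H)-one (trans-fused) | C=C1CC[C@@H]2C(=O)CCC[C@@]2(C)[C@@H]1CC[C@@H](C)CCO[Si](C)(C)C(C)(C)C | intermediate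
18 | tert-butyl{[(3R)-5-[(1R,4aS,8aS)-5-(methoxymethylidene)-8a-methyl-2-methylidenedecahydronaphthalen-1-yl]-3-methylpentyl]oxy}dimethylsilane (E/Z mixture) | C=C1CC[C@@H]2C(=COC)CCC[C@@]2(C)[C@@H]1CC[C@@H](C)CCO[Si](C)(C)C(C)(C)C | intermediate
19 | (4aR,5R,8aR)-5-[(3R)-5-{[tert-butyl(dimethyl)silyl]oxy}-3-methylpentyl]-4a-methyl-6-methylidenedecahydronaphthalene-1-carbaldehyde (C-1 epimers) | C=C1CC[C@@H]2C(C=O)CCC[C@@]2(C)[C@@H]1CC[C@@H](C)CCO[Si](C)(C)C(C)(C)C | intermediate
20 | (1R,4aS,5R,8aS)-5-[(3R)-5-{[tert-butyl(dimethyl)silyl]oxy}-3-methylpentyl]-1,4a-dimethyl-6-methylidenedecahydronaphthalene-1-carbaldehyde | C=C1CC[C@@H]2[C@](C)(C=O)CCC[C@@]2(C)[C@@H]1CC[C@@H](C)CCO[Si](C)(C)C(C)(C)C | intermediate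
21 | [(1R,4aS,5R,8aS)-5-[(3R)-5-{[tert-butyl(dimethyl)silyl]oxy}-3-methylpentyl]-1,4a-dimethyl-6-methylidenedecahydronaphthalen-1-yl]methanol | C=C1CC[C@@H]2[C@](C)(CO)CCC[C@@]2(C)[C@@H]1CC[C@@H](C)CCO[Si](C)(C)C(C)(C)C | intermediate
22 | (2R)-2-methylbutanoic acid | CC[C@@H](C)C(=O)O | starting material
23 | [(1R,4aS,5R,8aS)-5-[(3R)-5-{[tert-butyl(dimethyl)silyl]oxy}-3-methylpentyl]-1,4a-dimethyl-6-methylidenedecahydronaphthalen-1-yl]methyl (2R)-2-methylbutanoate | C=C1CC[C@@H]2[C@](C)(COC(=O)[C@H](C)CC)CCC[C@@]2(C)[C@@H]1CC[C@@H](C)CCO[Si](C)(C)C(C)(C)C | intermediate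
24 | (3R)-5-[(1R,4aS,5R,8aS)-5,8a-dimethyl-2-methylidene-5-({[(2R)-2-methylbutanoyl]oxy}methyl)decahydronaphthalen-1-yl]-3-methylpentanoic acid | C=C1CC[C@@H]2[C@](C)(COC(=O)[C@H](C)CC)CCC[C@@]2(C)[C@@H]1CC[C@@H](C)CC(=O)O | target

Total step count: 12.
Longest linear sequence: 12 steps (1 → 24; 7 enters at step 4 and 22 at step 11).

Steps most likely to fail

1. Step 7 (key step). The vinyl radical may close in the 7-endo mode at C11, be reduced or transfer a hydrogen atom before it cyclizes, or add to C9 with incomplete facial control. The fallback sets out from 13 and comes back at 17. TiCl4-mediated conjugate propargylation of 13 with allenyltributylstannane gives the 2-(but-3-ynyl) ketone F1. A palladium-hydride reductive enyne cyclization (Pd2(dba)3·CHCl3, AcOH, Et3SiH, toluene) then forms C8–C9 by hydropalladation of the alkyne, 6-exo carbopalladation of C9=C11 and silane reduction of the C11–Pd bond. K2CO3 in MeOH equilibrates C5 to give 17.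

2. Step 6. The bromine-deactivated allylsilane may add too slowly, so that the α-methylene ketone oligomerises, and the silyl enol ether may hydrolyse on isolation. The fallback sets out from 10 and comes back at 14. MeLi cleaves 10 to the lithium enolate, which is alkylated at C5 with 2-bromo-4-iodobut-1-ene (THF, HMPA) to give the bromoalkenyl ketone F2. Silylation under equilibrating conditions (Me3SiCl, NaI, Et3N, MeCN) should then give the more substituted enol ether 14.

3. Step 9. The hindered aldehyde enolate may be methylated on oxygen, or on carbon with eroded facial selectivity. The fallback sets out from 17 and comes back at 20. Reductive cyanation of the ketone (TosMIC, KOtBu, DME, EtOH; van Leusen reaction) gives the nitrile F3. LDA and MeI methylate the nitrile anion equatorially to the axial quaternary nitrile F4, and i-Bu2AlH followed by aqueous acid converts the nitrile into the aldehyde 20.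

Further compounds

F1 | step 7 | (3S)-2-(but-3-yn-1-yl)-3-[(1E,4R)-6-{[tert-butyl(dimethyl)silyl]oxy}-4-methylhex-1-en-1-yl]-3-methylcyclohexan-1-one (C-2 epimers) | C#CCCC1C(=O)CCC[C@@]1(C)/C=C/C[C@@H](C)CCO[Si](C)(C)C(C)(C)C
F2 | step 6 | (3S)-2-(3-bromobut-3-en-1-yl)-3-[(1E,4R)-6-{[tert-butyl(dimethyl)silyl]oxy}-4-methylhex-1-en-1-yl]-3-methylcyclohexan-1-one (C-2 epimers) | C=C(Br)CCC1C(=O)CCC[C@@]1(C)/C=C/C[C@@H](C)CCO[Si](C)(C)C(C)(C)C
F3 | step 9 | (4aR,5R,8aR)-5-[(3R)-5-{[tert-butyl(dimethyl)silyl]oxy}-3-methylpentyl]-4a-methyl-6-methylidenedecahydronaphthalene-1-carbonitrile (C-1 epimers) | C=C1CC[C@@H]2C(C#N)CCC[C@@]2(C)[C@@H]1CC[C@@H](C)CCO[Si](C)(C)C(C)(C)C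
F4 | step 9 | (1R,4aS,5R,8aS)-5-[(3R)-5-{[tert-butyl(dimethyl)silyl]oxy}-3-methylpentyl]-1,4a-dimethyl-6-methylidenedecahydronaphthalene-1-carbonitrile | C=C1CC[C@@H]2[C@](C)(C#N)CCC[C@@]2(C)[C@@H]1CC[C@@H](C)CCO[Si](C)(C)C(C)(C)C
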